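**Retrosynthetic overview**
- Target acid ⇐ its ethyl ester (saponification, last step).
- Oxane ring plus acrylate unit ⇐ lactol (5R)-5-homofarnesyloxan-2-ol + ethyl 2-(diethoxyphosphoryl)acrylate, by a new amine-relay Horner–Wadsworth–Emmons/SN2′ annulation (forms C2=Cα, then O1–C2; sets C2).
- Lactol ⇐ δ-lactone ⇐ enamine-catalysed asymmetric Michael addition of a C18 trienal to hexafluoroisopropyl acrylate, reduced in the same flask (sets C5, the first stereocentre).
- C18 trienal ⇐ (2E,6E)-farnesyl bromide + an acetal-bearing C3 Grignard reagent (copper-catalysed coupling).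
- Ring order: a temporary δ-lactone/lactol ring is made first; the annulation opens it and re-closes it as the only ring of the target, the 2,5-trans oxane.

Assumption: compounds 1, 2 (as its THF solution), 5 and 10 are taken as catalogue items; C2–C6 and O1 are the oxane atoms of the target and Cα is the acrylate carbon bonded to C2.

**Step 1**
Reactants: 1 (2E,6E)-farnesyl bromide [(2E,6E)-1-bromo-3,7,11-trimethyldodeca-2,6,10-triene]; 2 [2-(1,3-dioxolan-2-yl)ethyl]magnesium bromide
Product: 4 (5E,9E)-6,10,14-trimethylpentadeca-5,9,13-trienal, via dioxolane acetal 3 (not isolated)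
Conditions: 2 (1.3 equiv), Li2CuCl4 (3 mol%), THF, −20 → 0 °C; then 2 M HCl, THF, rt
Reagents that add atoms: water, O
Why: Copper-catalysed cross-coupling of a primary alkyl Grignard reagent with an allylic bromide (Kochi-type coupling) substitutes at the primary carbon without moving or isomerising the E-alkenes, and the acid quench hydrolyses the dioxolane (acetal hydrolysis) to the aldehyde.

**Step 2**
Reactants: 4 (5E,9E)-6,10,14-trimethylpentadeca-5,9,13-trienal; 5 1,1,1,3,3,3-hexafluoropropan-2-yl acrylate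
Product: 8 (5R)-5-[(3E,7E)-4,8,12-trimethyltrideca-3,7,11-trien-1-yl]oxan-2-one, via formyl ester 6 (not isolated), via hydroxy ester 7 (not isolated)
Conditions: 5 (2 equiv), (S)-α,α-diphenylprolinol trimethylsilyl ether (10 mol%), 4-nitrophenol (20 mol%), toluene, 0 °C → rt; evaporate excess 5; then NaBH4, EtOH, −20 → 0 °C; then PPTS (10 mol%), CH2Cl2, rt
Reagents that add atoms: none
Why: Enamine-catalysed asymmetric Michael addition of a linear aldehyde to an activated acrylate: the E-enamine of 4 is attacked on the face away from the CPh2(OSiMe3) group, which gives the R configuration at the new stereocentre (future C5), and in-flask NaBH4 reduction of the epimerisable aldehyde is followed by lactonisation with loss of hexafluoropropan-2-ol.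

**Step 3**
Reactants: 8 (5R)-5-[(3E,7E)-4,8,12-trimethyltrideca-3,7,11-trien-1-yl]oxan-2-one
Product: 9 (5R)-5-[(3E,7E)-4,8,12-trimethyltrideca-3,7,11-trien-1-yl]oxan-2-ol (mixture of anomers)
Conditions: i-Bu2AlH (1.1 equiv), CH2Cl2, −78 °C; aq. potassium sodium tartrate (KNaC4H4O6) work-up
Reagents that add atoms: none
Why: Partial reduction of a δ-lactone with i-Bu2AlH stops at the lactol because the tetrahedral aluminium alkoxide is stable at −78 °C, and C5 is not touched.

**Step 4**
Reactants: 9 (5R)-5-[(3E,7E)-4,8,12-trimethyltrideca-3,7,11-trien-1-yl]oxan-2-ol; 10 ethyl 2-(diethoxyphosphoryl)acrylate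
Product: 14 ethyl 2-[(2S,5R)-5-[(3E,7E)-4,8,12-trimethyltrideca-3,7,11-trien-1-yl]oxan-2-yl]prop-2-enoate, via ammonium phosphonate zwitterion 11 (not isolated), via open-chain hydroxy aldehyde 12 (not isolated), via allylic ammonium enoate 13 (not isolated)
Conditions: 10 (1.3 equiv), DABCO (1.5 equiv), MeCN, rt, 15 min; then 9, K2CO3 (2.0 equiv), rt → 45 °C
Reagents that add atoms: none
Why: Proposed new method: an amine-relay Horner–Wadsworth–Emmons/SN2′ annulation of a lactol, in which DABCO adds to the doubly activated alkene of 10 to give the phosphonate-stabilised zwitterion 11, whose aldol adduct with the open-chain aldehyde 12 has no α-hydrogen and so cannot take the Morita–Baylis–Hillman elimination path but loses diethyl phosphate (Horner–Wadsworth–Emmons olefination) to give the allylic ammonium enoate 13, the same species that Lewis bases generate from Morita–Baylis–Hillman carbonates; the tethered primary hydroxyl then closes the oxane by 6-exo attack at the β-carbon with expulsion of DABCO (SN2′) through a chair transition state with the C5 chain and the reacting alkene both equatorial, which sets C2 as S (2,5-trans, also the more stable diequatorial isomer); the closest known reactions are the tandem Michael/Horner–Wadsworth–Emmons olefination of 2-phosphonoacrylates with anionic nucleophiles and the amine-catalysed allylic etherification of Morita–Baylis–Hillman carbonates.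

**Step 5**
Reactants: 14 ethyl 2-[(2S,5R)-5-[(3E,7E)-4,8,12-trimethyltrideca-3,7,11-trien-1-yl]oxan-2-yl]prop-2-enoate
Product: 15 2-[(2S,5R)-5-[(3E,7E)-4,8,12-trimethyltrideca-3,7,11-trien-1-yl]oxan-2-yl]prop-2-enoic acid
Conditions: LiOH·H2O (3 equiv), THF/MeOH/H2O (3:1:1), 0 °C → rt; then 1 M HCl to pH 3, 0 °C
Reagents that add atoms: lithium hydroxide, [Li+].[OH-]
Why: Ester saponification (acyl–oxygen cleavage by hydroxide) frees the acid, and neither stereocentre is α to the carbonyl, so both are retained.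

**Compound list**
1 | (2E,6E)-farnesyl bromide | BrC/C=C(\C)CC/C=C(\C)CCC=C(C)C | starting material
2 | [2-(1,3-dioxolan-2-yl)ethyl]magnesium bromide | Br[Mg]CCC1OCCO1 | starting material
3 | 2-[(4E,8E)-5,9,13-trimethyltetradeca-4,8,12-trien-1-yl]-1,3-dioxolane | O1CCOC1CCC/C=C(\C)CC/C=C(\C)CCC=C(C)C | intermediate
4 | (5E,9E)-6,10,14-trimethylpentadeca-5,9,13-trienal | O=CCCC/C=C(\C)CC/C=C(\C)CCC=C(C)C | intermediate
5 | 1,1,1,3,3,3-hexafluoropropan-2-yl acrylate | C=CC(=O)OC(C(F)(F)F)C(F)(F)F | starting material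
6 | 1,1,1,3,3,3-hexafluoropropan-2-yl (4R,7E,11E)-4-formyl-8,12,16-trimethylheptadeca-7,11,15-trienoate | O=C(CC[C@@H](CC/C=C(\C)CC/C=C(\C)CCC=C(C)C)C=O)OC(C(F)(F)F)C(F)(F)F | intermediate
7 | 1,1,1,3,3,3-hexafluoropropan-2-yl (4R,7E,11E)-4-(hydroxymethyl)-8,12,16-trimethylheptadeca-7,11,15-trienoate | O=C(CC[C@@H](CC/C=C(\C)CC/C=C(\C)CCC=C(C)C)CO)OC(C(F)(F)F)C(F)(F)F | intermediate
8 | (5R)-5-[(3E,7E)-4,8,12-trimethyltrideca-3,7,11-trien-1-yl]oxan-2-one | O=C1CC[C@@H](CC/C=C(\C)CC/C=C(\C)CCC=C(C)C)CO1 | intermediate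
9 | (5R)-5-[(3E,7E)-4,8,12-trimethyltrideca-3,7,11-trien-1-yl]oxan-2-ol (anomeric mixture) | OC1CC[C@@H](CC/C=C(\C)CC/C=C(\C)CCC=C(C)C)CO1 | intermediate
10 | ethyl 2-(diethoxyphosphoryl)acrylate | C=C(C(=O)OCC)P(=O)(OCC)OCC | starting material
11 | DABCO adduct of 10: ethyl 3-(4-aza-1-azoniabicyclo[2.2.2]octan-1-yl)-2-(diethoxyphosphoryl)propanoate, carbanion at C2 (zwitterion) | CCOC(=O)[C-](C[N+]12CCN(CC1)CC2)P(=O)(OCC)OCC | intermediate
12 | (4R,7E,11E)-4-(hydroxymethyl)-8,12,16-trimethylheptadeca-7,11,15-trienal (open-chain tautomer of 9) | O=CCC[C@@H](CC/C=C(\C)CC/C=C(\C)CCC=C(C)C)CO | intermediate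
13 | 1-[(6R,9E,13E)-2-(ethoxycarbonyl)-6-(hydroxymethyl)-10,14,18-trimethylnonadeca-2,9,13,17-tetraen-1-yl]-4-aza-1-azoniabicyclo[2.2.2]octane diethyl phosphate (E/Z mixture at C2=C3) | CCOC(=O)C(C[N+]12CCN(CC1)CC2)=CCC[C@@H](CC/C=C(\C)CC/C=C(\C)CCC=C(C)C)CO.CCOP(=O)([O-])OCC | intermediate
14 | ethyl 2-[(2S,5R)-5-[(3E,7E)-4,8,12-trimethyltrideca-3,7,11-trien-1-yl]oxan-2-yl]prop-2-enoate | C=C(C(=O)OCC)[C@@H]1CC[C@@H](CC/C=C(\C)CC/C=C(\C)CCC=C(C)C)CO1 | intermediate
15 | 2-[(2S,5R)-5-[(3E,7E)-4,8,12-trimethyltrideca-3,7,11-trien-1-yl]oxan-2-yl]prop-2-enoic acid | C=C(C(=O)O)[C@@H]1CC[C@@H](CC/C=C(\C)CC/C=C(\C)CCC=C(C)C)CO1 | target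

**Totals**
Total step count: 5. Longest linear sequence: 5 steps (1 → 4 → 8 → 9 → 14 → 15).

**Three steps most likely to fail**

Step 4 (the proposed new annulation). The risks are that the hydroxyl group of 9 adds to 10 faster than DABCO does, that the hindered zwitterion olefinates the lactol slowly, and that the 2,5-trans to cis ratio is only moderate (the cis isomer would be removed by chromatography). The fallback uses known chemistry; it sets out from 9 and comes back at 14.
- Wittig olefination of 9 with Ph3P=CHCO2Et (toluene, 80 °C) gives ethyl (2E,6S,9E,13E)-6-(hydroxymethyl)-10,14,18-trimethylnonadeca-2,9,13,17-tetraenoate F1. The descriptor 6S reflects a priority change only; the spatial arrangement at that carbon is unchanged.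
- KOt-Bu (0.2 equiv, THF, 0 °C → rt) closes the ring by thermodynamically controlled oxa-Michael addition to the diequatorial ethyl 2-[(2S,5R)-5-[(3E,7E)-4,8,12-trimethyltrideca-3,7,11-trien-1-yl]oxan-2-yl]acetate F2.
- LiN(i-Pr)2 (THF, −78 °C) then dimethylmethylideneammonium iodide gives the Mannich base ethyl 3-(dimethylamino)-2-[(2S,5R)-5-[(3E,7E)-4,8,12-trimethyltrideca-3,7,11-trien-1-yl]oxan-2-yl]propanoate F3.
- MeI converts it into 3-ethoxy-N,N,N-trimethyl-3-oxo-2-[(2S,5R)-5-[(3E,7E)-4,8,12-trimethyltrideca-3,7,11-trien-1-yl]oxan-2-yl]propan-1-aminium iodide F4, and DBU eliminates trimethylamine to give 14.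

Step 2 (asymmetric Michael addition). The secondary-amine catalyst may be acylated or captured in an aza-Michael addition by the activated acrylate 5, and turnover or enantioselectivity may fall short. The fallback sets out from 4 and comes back at 9, so it bypasses 8 and step 3.
- The same catalyst adds 4 to the vinyl ketone 4-hydroxy-4-methylpent-1-en-3-one, an acrylate equivalent of the simple enone class for which enamine Michael additions are well established, giving (2R,5E,9E)-2-(4-hydroxy-4-methyl-3-oxopentyl)-6,10,14-trimethylpentadeca-5,9,13-trienal F5.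
- NaBH4 (MeOH, 0 °C) reduces both carbonyl groups to (6R,9E,13E)-6-(hydroxymethyl)-2,10,14,18-tetramethylnonadeca-9,13,17-triene-2,3-diol F6.
- NaIO4 (THF/H2O, rt) cleaves the 1,2-diol with loss of acetone, and the resulting hydroxy aldehyde closes to 9.

Step 1 (coupling and acetal hydrolysis in one flask). Some SN2′ coupling may occur, and the aqueous acid may trigger Prins-type cyclisation of the 5-enal or damage the polyene. The fallback is acid-free; it sets out from 1 and comes back at 4.
- Allylmagnesium bromide (THF, 0 °C) couples with 1 to give (5E,9E)-6,10,14-trimethylpentadeca-1,5,9,13-tetraene F7.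
- 9-Borabicyclo[3.3.1]nonane hydroborates only the terminal alkene, and NaOH/H2O2 gives (5E,9E)-6,10,14-trimethylpentadeca-5,9,13-trien-1-ol F8.
- Dess–Martin periodinane (NaHCO3, CH2Cl2) oxidises F8 to 4.

**Further compounds**
F1 | step 4 | ethyl (2E,6S,9E,13E)-6-(hydroxymethyl)-10,14,18-trimethylnonadeca-2,9,13,17-tetraenoate | CCOC(=O)/C=C/CC[C@@H](CC/C=C(\C)CC/C=C(\C)CCC=C(C)C)CO
F2 | step 4 | ethyl 2-[(2S,5R)-5-[(3E,7E)-4,8,12-trimethyltrideca-3,7,11-trien-1-yl]oxan-2-yl]acetate | CCOC(=O)C[C@@H]1CC[C@@H](CC/C=C(\C)CC/C=C(\C)CCC=C(C)C)CO1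
F3 | step 4 | ethyl 3-(dimethylamino)-2-[(2S,5R)-5-[(3E,7E)-4,8,12-trimethyltrideca-3,7,11-trien-1-yl]oxan-2-yl]propanoate | CCOC(=O)C(CN(C)C)[C@@H]1CC[C@@H](CC/C=C(\C)CC/C=C(\C)CCC=C(C)C)CO1
F4 | step 4 | 3-ethoxy-N,N,N-trimethyl-3-oxo-2-[(2S,5R)-5-[(3E,7E)-4,8,12-trimethyltrideca-3,7,11-trien-1-yl]oxan-2-yl]propan-1-aminium iodide | CCOC(=O)C(C[N+](C)(C)C)[C@@H]1CC[C@@H](CC/C=C(\C)CC/C=C(\C)CCC=C(C)C)CO1.[I-]
F5 | step 2 | (2R,5E,9E)-2-(4-hydroxy-4-methyl-3-oxopentyl)-6,10,14-trimethylpentadeca-5,9,13-trienal | CC(C)(O)C(=O)CC[C@@H](CC/C=C(\C)CC/C=C(\C)CCC=C(C)C)C=O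
F6 | step 2 | (6R,9E,13E)-6-(hydroxymethyl)-2,10,14,18-tetramethylnonadeca-9,13,17-triene-2,3-diol | CC(C)(O)C(O)CC[C@@H](CC/C=C(\C)CC/C=C(\C)CCC=C(C)C)CO
F7 | step 1 | (5E,9E)-6,10,14-trimethylpentadeca-1,5,9,13-tetraene | C=CCC/C=C(\C)CC/C=C(\C)CCC=C(C)C
F8 | step 1 | (5E,9E)-6,10,14-trimethylpentadeca-5,9,13-trien-1-ol | OCCCC/C=C(\C)CC/C=C(\C)CCC=C(C)C
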